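## Retrosynthetic overview

- The strategy rests on C6 and C7, the adjacent quaternary carbons of the cyclohexene ring. Each carries an ethyl group on one face and a one-carbon group (styryl Cα, CO2H) on the other, which is the pattern of a cis-2,3-diethylmaleic anhydride unit. Cutting C5–C6 and C7–C7a gives the anhydride and a C2-symmetric 1-amino-3-siloxybutadiene; this [4+2] forms the six-membered ring first.
- With a symmetric dienophile the endo and exo adducts give antipodal enones once the amine is lost, so the cycloaddition must be both face- and endo-selective.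
- Carbon nucleophiles are expected to attack C7a anti to the angular ethyl groups, which is the wrong face for C1. C1 is therefore attached without stereochemical consequence (Mukaiyama–Michael, then Saegusa–Ito). H (at C7a) and C3 (at C3a) are then delivered to the open anhydride face, which gives the trans ring fusion.
- C4 ketone → enol triflate → methyl (C4=C5); the anhydride is half-reduced at the C6 carbonyl and olefinated to the E-styryl acid.
- The cyclopentanone (second ring) is closed last by Dieckmann condensation (C2–C3), followed by C3 methylation and decarboxylation; C1 and C3 are set by equilibration.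

Key step: step 3

Remark (labels): atom labels C1–C7a are those of the target hydrindanone and are used for all intermediates; β is the face of the six-membered ring carrying the C6/C7 ethyl groups, α the face carrying the two carbonyl-derived groups.
Remark (assumption): the diene face is taken to be shielded by the phenyl group on the pyrrolidine carbon lying syn to the C7a–H of the diene; with endo addition this makes the (2R,5R) amine the matched antipode. If induction runs the other way, the equally available (2S,5S) amine is used and nothing else changes.
Remark (C1): C1 is carried as a mixture of epimers (no stereodescriptor in the SMILES) from step 6 to step 14 and is set in step 15.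

## Route

Step 1
Reactants: 1 (E)-4-methoxybut-3-en-2-one; 2 (2R,5R)-2,5-diphenylpyrrolidine
Product: 3 (E)-4-[(2R,5R)-2,5-diphenylpyrrolidin-1-yl]but-3-en-2-one
Conditions: MeOH, 50 °C
Reagents that add atoms: none
Why: Conjugate addition–elimination of the secondary amine on the β-methoxy enone (vinylogous transamidation) should give the E vinylogous amide; no stereocentre is formed and those of the pyrrolidine are untouched.

Step 2
Reactants: 3 vinylogous amide
Product: 4 (2R,5R)-1-[(1E)-3-(tert-butyldimethylsilyloxy)buta-1,3-dien-1-yl]-2,5-diphenylpyrrolidine
Conditions: KHMDS, THF, −78 °C; TBSCl, −78 → 25 °C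
Reagents that add atoms: tert-butyldimethylsilyl chloride, CC(C)(C)[Si](C)(C)Cl
Why: Deprotonation of the methyl ketone and O-silylation of the cross-conjugated enolate is the standard entry to 1-amino-3-siloxydienes; the E enamine geometry is retained.

Step 3
Reactants: 4 aminosiloxy diene; 5 2,3-diethylmaleic anhydride
Product: 6 3a,7a-diethyl-6-(tert-butyldimethylsilyloxy)-4-[(2R,5R)-2,5-diphenylpyrrolidin-1-yl]-3a,4,7,7a-tetrahydroisobenzofuran-1,3-dione (endo adduct: amine cis to the anhydride carbonyls)
Conditions: PhMe, 12 kbar, 25 °C
Reagents that add atoms: none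
Why: Normal-electron-demand Diels–Alder reaction, concerted but asynchronous (the amino- and siloxy-activated terminus C5 bonds ahead of C7a); the closest known reaction type is the cycloaddition of 1-amino-3-siloxybutadienes bearing C2-symmetric 2,5-diarylpyrrolidines with α-substituted dienophiles, and pressure replaces heat because tetrasubstituted dialkylmaleic anhydrides are sluggish. The cyclohexene ring is closed by the intermolecular [4+2] itself, the two σ-bonds C5–C6 and C7–C7a forming suprafacially on the anhydride. C6 and C7 therefore inherit the cis geometry of the dienophile, both ethyl groups on one face and both carbonyls on the other. Their absolute sense is fixed by two elements acting together: the phenyl group on the pyrrolidine carbon syn to the C7a–H shields one diene face, and the anhydride ring sits endo under C3a–C4 while the ethyl groups point away from the diene. The step thus needs π-facial and endo selectivity at once, since exo addition to the same diene face would give the antipodal C6/C7 pair once the amine is lost; the C7a amino centre itself is transient. As endo and exo adducts are diastereomers, a minor exo isomer can be removed before step 4.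

Step 4
Reactants: 6 Diels–Alder adduct
Product: 8 cis-3a,7a-diethyl-7,7a-dihydroisobenzofuran-1,3,6(3aH)-trione (enone anhydride: C4=O with C3a=C7a), via amino ketone 7 (not isolated)
Conditions: HF·pyridine, MeCN, 0 → 25 °C; acidic work-up
Reagents that add atoms: none
Why: Protodesilylation of the silyl enol ether gives the β-amino ketone, which loses the protonated pyrrolidine by E1cB elimination to the enone; the quaternary C6/C7 are untouched and the acidic work-up keeps the liberated auxiliary protonated and away from the anhydride.

Step 5
Reactants: 9 methyl butanoate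
Product: 10 1-methoxy-1-(trimethylsilyloxy)but-1-ene (E/Z mixture)
Conditions: LDA, THF, −78 °C; TMSCl
Reagents that add atoms: chlorotrimethylsilane, C[Si](C)(C)Cl
Why: Standard O-silylation of an ester enolate to the ketene silyl acetal; its geometry is irrelevant because C1 is equilibrated later.

Step 6
Reactants: 8 enone anhydride; 10 ketene silyl acetal
Product: 11 Michael adduct as its trimethylsilyl enol ether (C4–OTMS with C3a=C4; C7a bears CH(Et)CO2Me, expected on the α face; C1 epimers)
Conditions: TMSOTf (10 mol %), CH2Cl2, −78 °C; Et3N quench
Reagents that add atoms: none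
Why: Lewis acid-catalysed Mukaiyama–Michael addition brings C1 with its ethyl group and the future C2 carboxyl to C7a and traps O4 as the regiodefined silyl enol ether; the nucleophile should enter anti to the angular ethyl groups, but neither the C7a nor the C1 configuration matters since C7a becomes sp2 in step 7 and C1 is epimerisable.

Step 7
Reactants: 11 silyl enol ether
Product: 12 β-substituted enone anhydride (C4=O, C3a=C7a, C7a–CH(Et)CO2Me; C1 epimers)
Conditions: Pd(OAc)2 (1.1 equiv), MeCN, 25 °C
Reagents that add atoms: none
Why: Saegusa–Ito dehydrogenation; the palladium enolate bound at C3a can only β-eliminate the C7a hydrogen, so the enone is regenerated with C1 now attached to the sp2 carbon C7a.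

Step 8
Reactants: 12 β-substituted enone anhydride
Product: 14 keto diester anhydride (C4 ketone; C7a–H α and C7a–CH(Et)CO2Me β; C3a–CH2CO2Me α and C3a–H β), via diphenylsilyl enol ether 13 (not isolated)
Conditions: [(Ph3P)CuH]6 (cat.), Ph2SiH2, PhMe, 0 → 25 °C; then TBAT, BrCH2CO2Me, CH2Cl2, 25 °C
Reagents that add atoms: methyl bromoacetate, COC(=O)CBr
Why: Copper hydride 1,4-reduction (conjugate hydrosilylation) followed by fluoride-promoted alkylation of the regiodefined silyl enol ether is a known tandem route to trans-2,3-disubstituted cycloalkanones. Hydride should reach C7a on the α face, anti to the angular C7 and C6 ethyl groups and past the flat, tied-back anhydride, which leaves C1 β. The enolate is then alkylated at C3a anti to the new β substituent and to the axial C7 ethyl group, setting the trans relationship of the two ring-fusion carbons.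

Step 9
Reactants: 14 keto diester anhydride
Product: 15 enol triflate (C4–OTf, C4=C5)
Conditions: KHMDS, THF, −78 °C; PhNTf2, −78 → 0 °C
Reagents that add atoms: N-phenylbis(trifluoromethanesulfonimide), O=S(=O)(N(c1ccccc1)S(=O)(=O)C(F)(F)F)C(F)(F)F
Why: Kinetic deprotonation of the ketone at the C5 methylene (rather than the tertiary C3a–H or the less acidic ester α-positions) and O-triflation give the Δ4,5 enol triflate without touching C3a.

Step 10
Reactants: 15 enol triflate
Product: 16 methyl alkene anhydride (C4–CH3, C4=C5)
Conditions: SnMe4, Pd(PPh3)4 (cat.), LiCl, DMF, 80 °C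
Reagents that add atoms: tetramethylstannane, C[Sn](C)(C)C
Why: Stille cross-coupling of the enol triflate installs the C4 methyl group with the double bond fixed at C4=C5 under neutral conditions that spare the anhydride and the esters.

Step 11
Reactants: 16 methyl alkene anhydride
Product: 17 hydroxy lactone (C6–CH(OH)–O–C(=O)–C7; lactol epimers)
Conditions: LiAlH(OtBu)3, THF, −78 → −30 °C; aq. NaHSO4
Reagents that add atoms: none
Why: Half-reduction of a cyclic anhydride by a bulky alkoxyaluminium hydride stops at the tetrahedral aluminate and leaves methyl esters alone; attack is expected at the C6 carbonyl, whose only ring-side neighbour is the vinylic C5–H, whereas the C7 carbonyl is flanked by the substituted sp3 carbon C7a.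

Step 12
Reactants: 17 hydroxy lactone
Product: 18 styryl acid diester (C6–(E)-CH=CHPh, C7–CO2H)
Conditions: BnPBu3Br, NaHMDS, THF, 0 °C (ylide preformed, 2.5 equiv); then 17, 0 → 40 °C; aq. citric acid
Reagents that add atoms: benzyltributylphosphonium bromide, CCCC[P+](CCCC)(CCCC)Cc1ccccc1.[Br-]
Why: Wittig olefination of the aldehyde–carboxylate that is in equilibrium with the lactol under base; a trialkylphosphonium benzylide is a semi-stabilised ylide that should give the E-styrene, its low basicity leaves the ester α-hydrogens alone, and the quaternary C6/C7 cannot epimerise.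

Step 13
Reactants: 18 styryl acid diester
Product: 19 trans-fused hydrindanone β-keto ester acid (C2 ketone, C3–CO2Me)
Conditions: LiHMDS (3.5 equiv), THF, −78 → 0 °C; aq. HCl
Reagents that add atoms: none
Why: Dieckmann condensation: the enolate of the C3 acetate attacks the C2 ester (5-exo-trig) and the product is held as its stabilised β-keto ester enolate; the trans-diequatorial side chains set in step 8 close to the trans-fused cyclopentanone, and the hindered C7 carboxylate is a spectator.

Step 14
Reactants: 19 β-keto ester acid
Product: 20 C3-methylated β-keto ester, C7 methyl ester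
Conditions: MeI, K2CO3, DMF, 25 °C
Reagents that add atoms: iodomethane, CI
Why: C-alkylation of the β-keto ester places the methyl group on C3 regiospecifically and the carboxylate is O-methylated in the same operation; the C3 configuration is irrelevant because the ester is removed next.

Step 15
Reactants: 20 dimethyl ester
Product: 22 target acid CNP0178058.1, via keto diacid 21 (not isolated)
Conditions: LiI, 2,4,6-collidine, reflux; then DBU, THF, 25 °C; 1 M HCl
Reagents that add atoms: none
Why: Iodide cleaves both methyl esters by SN2 at the methyl carbon (insensitive to the hindrance at C7) and the β-keto acid decarboxylates. Base then equilibrates the two enolisable centres to the all-trans arrangement expected to be the more stable (C1 ethyl trans to C7, C3 methyl trans to C4), which is the target configuration; the ring-fusion centres are not enolisable.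

## Compound list

1 | (E)-4-methoxybut-3-en-2-one | CO/C=C/C(C)=O | starting material
2 | (2R,5R)-2,5-diphenylpyrrolidine | N1[C@@H](c2ccccc2)CC[C@@H]1c3ccccc3 | starting material
3 | (E)-4-[(2R,5R)-2,5-diphenylpyrrolidin-1-yl]but-3-en-2-one | CC(=O)/C=C/N1[C@@H](c2ccccc2)CC[C@@H]1c3ccccc3 | intermediate
4 | (2R,5R)-1-[(1E)-3-(tert-butyldimethylsilyloxy)buta-1,3-dien-1-yl]-2,5-diphenylpyrrolidine | C=C(O[Si](C)(C)C(C)(C)C)/C=C/N1[C@@H](c2ccccc2)CC[C@@H]1c3ccccc3 | intermediate
5 | 2,3-diethylmaleic anhydride | CCC1=C(CC)C(=O)OC1=O | starting material
6 | endo Diels–Alder adduct (amino silyl enol ether anhydride) | C1=C(O[Si](C)(C)C(C)(C)C)C[C@]2(CC)C(=O)OC(=O)[C@]2(CC)[C@@H]1N3[C@@H](c4ccccc4)CC[C@@H]3c5ccccc5 | intermediate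
7 | β-amino ketone anhydride | C1C(=O)C[C@]2(CC)C(=O)OC(=O)[C@]2(CC)[C@@H]1N3[C@@H](c4ccccc4)CC[C@@H]3c5ccccc5 | intermediate (not isolated)
8 | cis-3a,7a-diethyl-7,7a-dihydroisobenzofuran-1,3,6(3aH)-trione (enone anhydride) | O=C1C[C@]2(CC)C(=O)OC(=O)[C@]2(CC)C=C1 | intermediate
9 | methyl butanoate | CCCC(=O)OC | starting material
10 | 1-methoxy-1-(trimethylsilyloxy)but-1-ene (E/Z) | CCC=C(OC)O[Si](C)(C)C | intermediate
11 | Michael adduct, trimethylsilyl enol ether (C1 on α face at C7a, C1 epimers) | C[Si](C)(C)OC1=C[C@@H](C(CC)C(=O)OC)[C@@]2(CC)C(=O)OC(=O)[C@@]2(CC)C1 | intermediate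
12 | β-substituted enone anhydride (C1 epimers) | O=C1C=C(C(CC)C(=O)OC)[C@@]2(CC)C(=O)OC(=O)[C@@]2(CC)C1 | intermediate
13 | diphenylsilyl enol ether (H7a α, C1 β) | O(C1=C[C@H](C(CC)C(=O)OC)[C@@]2(CC)C(=O)OC(=O)[C@@]2(CC)C1)[SiH](c3ccccc3)c4ccccc4 | intermediate (not isolated)
14 | keto diester anhydride (C3a–CH2CO2Me α, C7a–CH(Et)CO2Me β) | COC(=O)C[C@@H]1C(=O)C[C@]2(CC)C(=O)OC(=O)[C@]2(CC)[C@H]1C(CC)C(=O)OC | intermediate
15 | enol triflate (C4–OTf, C4=C5) | COC(=O)C[C@@H]1C(OS(=O)(=O)C(F)(F)F)=C[C@]2(CC)C(=O)OC(=O)[C@]2(CC)[C@H]1C(CC)C(=O)OC | intermediate
16 | methyl alkene anhydride (C4–CH3, C4=C5) | COC(=O)C[C@@H]1C(C)=C[C@]2(CC)C(=O)OC(=O)[C@]2(CC)[C@H]1C(CC)C(=O)OC | intermediate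
17 | hydroxy lactone (lactol carbon on C6, lactone carbonyl on C7) | COC(=O)C[C@@H]1C(C)=C[C@]2(CC)C(O)OC(=O)[C@]2(CC)[C@H]1C(CC)C(=O)OC | intermediate
18 | styryl acid diester | COC(=O)C[C@@H]1C(C)=C[C@@](/C=C/c2ccccc2)(CC)[C@](CC)(C(=O)O)[C@H]1C(CC)C(=O)OC | intermediate
19 | hydrindanone β-keto ester acid | CCC1C(=O)C(C(=O)OC)[C@@H]2C(C)=C[C@@](/C=C/c3ccccc3)(CC)[C@](CC)(C(=O)O)[C@H]21 | intermediate
20 | C3-methylated β-keto ester, C7 methyl ester | CCC1C(=O)C(C)(C(=O)OC)[C@@H]2C(C)=C[C@@](/C=C/c3ccccc3)(CC)[C@](CC)(C(=O)OC)[C@H]21 | intermediate
21 | keto diacid | CCC1C(=O)C(C)(C(=O)O)[C@@H]2C(C)=C[C@@](/C=C/c3ccccc3)(CC)[C@](CC)(C(=O)O)[C@H]21 | intermediate (not isolated)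
22 | CNP0178058.1 | CC[C@@H]1C(=O)[C@@H](C)[C@@H]2C(C)=C[C@@](/C=C/c3ccccc3)(CC)[C@](CC)(C(=O)O)[C@H]21 | target

Total step count: 15. Longest linear sequence: 14 steps (steps 1–4 and 6–15; step 5 is a one-step side branch).

## Steps most likely to fail

Step 3. The cycloaddition may be too slow: a tetrasubstituted dienophile meets a diene carrying a bulky amine, and C-acylation or decomposition of the electron-rich diene could outrun ring formation. The fallback keeps the disconnection and the auxiliary but replaces the anhydride by a strain-activated stand-in. It sets out from 4 and returns at 8. Diethyl squarate is converted by ethyllithium addition and acid-mediated rearrangement into 3-ethoxy-4-ethylcyclobut-3-ene-1,2-dione F1, and a second round gives 3,4-diethylcyclobut-3-ene-1,2-dione F2. Cycloaddition of F2 with 4, under the same facial and endo arguments, should give the bicyclo[4.2.0]octenedione adduct F3. HF·pyridine then gives the enone diketone F4, and Baeyer–Villiger oxidation of the 1,2-diketone (mCPBA, NaHCO3, CH2Cl2) inserts oxygen between the two carbonyl groups to give 8.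

Step 8. Hydride transfer to the congested C7a may occur on the β (ethyl) face, which would mean that the facial preference of the enone is the reverse of the one assumed. In that case the ketene acetal in step 6 will also have put C1 on the β face, and the Michael adduct is the C7a-epimeric silyl enol ether F5, which already has the correct C7a configuration. The fallback sets out from 8 (with 10) and returns at 14: F5 is alkylated directly with TBAT and methyl bromoacetate at C3a, anti to C1, and steps 7 and 8 are dropped. Whichever face nucleophiles prefer, one of the two sequences therefore leads to 14.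

Step 11. The hydride may not discriminate well enough between the C6 and C7 carbonyl groups, or may over-reduce to the lactone; regioisomeric lactols cannot be recycled. The fallback replaces the kinetic hydride reduction by a two-stage acyl substitution/hydrogenolysis and sets out from 16, returning at 17. Thiolysis of 16 (EtSH, Et3N, cat. DMAP, CH2Cl2) should open the anhydride at the less hindered carbonyl to give the C6 S-ethyl thioester C7 acid F6. The hemithioester is a stable, separable compound, and any regioisomer reverts to 16 on warming with acetic anhydride. Fukuyama reduction of F6 (Et3SiH, Pd/C, acetone) then gives the aldehyde acid, which closes to 17.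

Further compounds
F1 | step 3 | 3-ethoxy-4-ethylcyclobut-3-ene-1,2-dione | CCOC1=C(CC)C(=O)C1=O
F2 | step 3 | 3,4-diethylcyclobut-3-ene-1,2-dione | CCC1=C(CC)C(=O)C1=O
F3 | step 3 | cyclobutanedione cycloadduct (amino silyl enol ether) | C1=C(O[Si](C)(C)C(C)(C)C)C[C@]2(CC)C(=O)C(=O)[C@]2(CC)[C@@H]1N3[C@@H](c4ccccc4)CC[C@@H]3c5ccccc5
F4 | step 3 | enone cyclobutane-1,2-dione | O=C1C[C@]2(CC)C(=O)C(=O)[C@]2(CC)C=C1
F5 | step 8 | C7a epimer of 11 (C1 on β face, C1 epimers) | C[Si](C)(C)OC1=C[C@H](C(CC)C(=O)OC)[C@@]2(CC)C(=O)OC(=O)[C@@]2(CC)C1
F6 | step 11 | C6 S-ethyl thioester C7 acid | COC(=O)C[C@@H]1C(C)=C[C@](CC)(C(=O)SCC)[C@](CC)(C(=O)O)[C@H]1C(CC)C(=O)OC
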